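## The problem

The target is an acyclic 8-O-4′ neolignan. Ring A (4-hydroxy-3,5-dimethoxyphenyl) sits on the benzylic carbinol carbon C7, C8 carries an aryl ether oxygen to ring B (2,6-dimethoxy-4-[(E)-prop-1-enyl]phenyl), and C9 is a methyl group. No ring has to be closed, so the task is to join two arenes through the C7–C8 bond and the C8–O bond. The only stereocentres are the adjacent C7 and C8, which must be 7R,8S (erythro, anti in the zigzag drawing). Nothing else in the molecule is stereogenic, so absolute control has to come from a catalyst, a reagent or the chiral pool. C8 can direct a reduction or addition at C7, but an aryloxy group is a small, poorly chelating director, so a method that sets both centres at once is preferable. The ring B oxygen lies between two methoxy groups, which makes it a hindered nucleophile towards a secondary carbon. The (E)-propenyl styrene does not tolerate hydrogenation, hydroboration, strong acid or strong Lewis acids. The free phenol para to the benzylic carbinol can form a quinone methide under acid, base or heat, which would scramble C7. The enabling feature is that if C9 is carried as an ester, the C8–H bond lies between the C7 ketone and the C9 ester and also bears the aryloxy oxygen. C8 then epimerises freely, and one selective reduction at C7 can fix both centres.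

## Retrosynthesis

Target 15 is traced back to its ring A allyl ether 14 by cutting the O–allyl bond. The phenol has to be masked from the acid chloride stage onward, and the mask must leave without touching the propenyl group or the carbinol. A benzyl ether would need hydrogenolysis and an acetal would need acid. An allyl ether falls to Pd(PPh3)4 and an amine at room temperature. The forward step only asks that the allyl aryl ether be ionised while the propenyl arene is ignored.

Compound 14 is traced through tosylate 13 and diol 12 to the hydroxy ester 11: the C9–H bonds are exchanged for C9–O bonds. The methyl comes from hydride displacement of the primary tosylate, the tosylate from selective sulfonylation of the diol, and the diol from reduction of the ester. This costs three steps, but it places at C9 the activating group that the key step needs. The neighbouring option, reducing a 2-aryloxypropiophenone with C9 already a methyl, leaves C8 far less acidic and gives up the dynamic resolution. The forward steps must reduce the ester without retro-aldol cleavage or hydroboration, distinguish primary from secondary hydroxyl, and displace the tosylate faster than the C7 alkoxide can close an oxetane.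

Compound 11 is traced to the racemic keto ester 10 by cutting the C7–H bond. This is the key disconnection. Ester 11 is the anti-(2R,3R) isomer; it maps onto 7R,8S in the target because the C9 ester outranks C7 at C8 whereas the methyl does not. In 10 the C8 centre is stereochemically meaningless, so the precursor can be made with no stereocontrol at all. The forward reaction must choose one carbonyl face and one C8 epimer, while enolisation keeps the two epimers in equilibrium.

Compound 10 is cut at C7–C8 into the lithium enolate 9 of aryloxyacetate 4 and the acid chloride 8 (crossed Claisen acylation). The alternative cut at C8–O would require the doubly ortho-substituted phenoxide of 2 to displace an α-halo β-keto ester, with halophilic attack as a competing path. An aldol addition followed by oxidation would form the same bond with one more redox step and is kept as the fallback. The precursors are two monoaryl fragments of similar size, and the forward step asks only for C- over O-acylation.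

Acid chloride 8 comes from acid 7, and 7 from syringic acid 5 by double allylation to the allyl ester 6 and saponification in the same flask. Both are functional group changes on a commercial arene.

Ester 4 is cut at the phenol O–CH2 bond into (E)-propenylphenol 2 and ethyl bromoacetate 3. Phenol 2 comes from commercial 4-allyl-2,6-dimethoxyphenol 1 by moving the double bond into conjugation. The propenyl group is therefore present from the first step and is never exposed to a reagent that attacks it.

## Roads not taken

Alternative 1: The C7–O and C8–H bonds are removed together, leading back to the Z aryl enol ether A2. In the forward direction monoisopinocampheylborane adds syn across C7=C8, boron to C7 and hydrogen to C8, and oxidation gives the carbinol A1. Syn addition to the Z alkene gives the erythro relationship, and the chiral borane sets the absolute sense. The merits are real: C9 is a methyl from the start, so the three-step ester-to-methyl sequence of the chosen plan disappears, and the stereochemical outcome follows from a known model without a screen. The weak points are structural. A geometrically pure Z trisubstituted enol ether carrying the hindered ring B oxygen is not easy to make. The intermediate has boron on C7 and a good aryloxide leaving group on C8, the arrangement that undergoes β-elimination. The donor strength of the enol ether oxygen, on which the regiochemistry rests, is lowered by the aryl group. The propenyl group cannot be present during hydroboration, so ring B is carried as a bromide and the alkene is added later by cross-coupling, followed by removal of the silylethoxymethyl group. Against the better redox economy of this road, the chosen plan offers a catalytic stereo-defining step, no elimination-prone intermediate, and the propenyl group in place throughout.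

Alternative 2: The C7–C1 bond to ring A is cut. The aryllithium from bromide A5 is transmetalated with ClTi(OiPr)3 and the resulting ArTi(OiPr)3 adds to the (S)-aldehyde A4, giving the silyl ether A3 of the target by Felkin–Anh control. A4 would come from phenol 2 and ethyl (R)-lactate A6 by Mitsunobu etherification with inversion, followed by reduction. This is the shortest and most convergent road: C8 comes from the chiral pool, C9 is already a methyl, and only a desilylation follows the key step. In step count it is clearly better than the chosen plan. Its weak points are that a hindered phenol must be etherified at a secondary carbon, that α-aryloxy aldehydes racemise easily and any loss at C8 is permanent, and that C7 rests on substrate control by one small aryloxy-bearing centre, so a diastereomer mixture is likely. The chosen plan accepts four more steps in return for catalyst control of both centres and for a C8 centre whose lability is used instead of feared.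

Alternative 3: The C7–C8 bond is cut as an auxiliary aldol. The chlorotitanium enolate of acyl oxazolidinethione A8 (TiCl4, (−)-sparteine) adds to aldehyde A9 precomplexed with TiCl4 and should give the anti adduct A7. The step forms the C–C bond and both stereocentres at once, and it has a rational transition-state model. In predictability before any experiment it is at least equal to a reductase screen. Reductive removal of the auxiliary would lead to a diol like 12, so the end game and overall length are about the same as in the chosen plan. The weak points are the stoichiometric auxiliary and more than two equivalents of TiCl4 in contact with an electron-rich propenyl arene and many methoxy donors. In addition, the anti-selective glycolate aldol is established for alkyl and allyl ethers and not for a bulky, weakly basic aryloxy group, and the electron-rich aromatic aldehyde is a sluggish partner. The chosen plan forms the same bond by a simple racemic Claisen acylation and sets the stereocentres in neutral water with a catalyst, at the price of having to find the right enzyme.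

Key step: step 6

Remark: the reductase of step 6 is specified by its outcome (the panel member that gives the anti-(2R,3R) alcohol), because the variant can only be fixed by a screen. Step 3 is counted as one step because the allyl ester is saponified in the same flask.

## Route

Step 1
Reactants: 1 4-allyl-2,6-dimethoxyphenol
Product: 2 (E)-2,6-dimethoxy-4-(prop-1-enyl)phenol
Conditions: RuHCl(CO)(PPh3)3 (cat.), toluene, 80 °C
Reagents that add atoms: none
Why: Ruthenium hydride-catalysed alkene isomerisation (reversible hydrometalation and β-hydride elimination) moves the double bond into conjugation with ring B; the conjugated E-propenyl arene is the thermodynamic product and the free phenol is tolerated.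

Step 2
Reactants: 2 (E)-2,6-dimethoxy-4-(prop-1-enyl)phenol; 3 ethyl bromoacetate
Product: 4 ethyl 2-[2,6-dimethoxy-4-((E)-prop-1-enyl)phenoxy]acetate
Conditions: K2CO3, acetone, reflux
Reagents that add atoms: none
Why: Williamson ether synthesis; the α-bromo ester is a very reactive SN2 electrophile, so even the phenoxide flanked by two methoxy groups is alkylated, and carbonate leaves the propenyl group and the ester alone.

Step 3
Reactants: 5 syringic acid
Product: 7 4-(allyloxy)-3,5-dimethoxybenzoic acid, via allyl 4-(allyloxy)-3,5-dimethoxybenzoate 6 (not isolated)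
Conditions: allyl bromide (2.5 equiv), K2CO3, DMF, 60 °C; then NaOH, MeOH/H2O, 60 °C; then HCl
Reagents that add atoms: allyl bromide, C=CCBr
Why: Double O-alkylation of phenoxide and carboxylate followed by saponification in the same flask; hydroxide cleaves the allyl ester but not the aryl allyl ether.

Step 4
Reactants: 7 4-(allyloxy)-3,5-dimethoxybenzoic acid
Product: 8 4-(allyloxy)-3,5-dimethoxybenzoyl chloride
Conditions: (COCl)2, DMF (cat.), CH2Cl2, 0 °C to rt; evaporate, use crude
Reagents that add atoms: oxalyl chloride, O=C(Cl)C(=O)Cl
Why: Acid chloride formation through the chloroiminium species from DMF and oxalyl chloride; the allyl and methyl ethers are inert under these conditions.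

Step 5
Reactants: 4 ethyl 2-[2,6-dimethoxy-4-((E)-prop-1-enyl)phenoxy]acetate; 8 4-(allyloxy)-3,5-dimethoxybenzoyl chloride
Product: 10 racemic ethyl 3-[4-(allyloxy)-3,5-dimethoxyphenyl]-2-[2,6-dimethoxy-4-((E)-prop-1-enyl)phenoxy]-3-oxopropanoate, via lithium enolate of the aryloxyacetate 9 (not isolated)
Conditions: LiN(SiMe3)2 (2.1 equiv), THF, −78 °C; then 8 in THF, −78 to −40 °C; aq. NH4Cl
Reagents that add atoms: none
Why: Crossed Claisen condensation (C-acylation of a preformed lithium ester enolate by an aroyl chloride); the second equivalent of base turns the product into its enolate as it forms, which shields it from a second acylation. The new C8 centre is deliberately racemic and labile.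

Step 6
Reactants: 10 racemic ethyl 3-[4-(allyloxy)-3,5-dimethoxyphenyl]-2-[2,6-dimethoxy-4-((E)-prop-1-enyl)phenoxy]-3-oxopropanoate
Product: 11 ethyl (2R,3R)-3-[4-(allyloxy)-3,5-dimethoxyphenyl]-2-[2,6-dimethoxy-4-((E)-prop-1-enyl)phenoxy]-3-hydroxypropanoate
Conditions: ketoreductase (panel hit for the anti-(2R,3R) alcohol), NADP+ (cat.), glucose dehydrogenase, D-glucose, KH2PO4/K2HPO4 buffer pH 7.0, DMSO (10% v/v), 30 °C, pH held with NaOH
Reagents that add atoms: none
Why: This is a dynamic kinetic resolution by enzymatic ketone reduction, the closest known reaction type being ketoreductase reductions of α-substituted β-keto esters that racemise in situ. The enzyme binds one C8 epimer of 10 and passes the hydride of NADPH to the Si face of the C7 carbonyl while an active-site acid protonates the oxygen; glucose dehydrogenase and D-glucose return NADP+ to NADPH, so only hydrogen is added. No ring is closed. C7 is set by the enzyme's choice of carbonyl face and C8 by its preference for the 2R epimer, so both centres and the anti relationship are under catalyst control and not substrate control. The step needs epimerisation at C8 to be faster than reduction of the unwanted epimer. The substrate secures this because the C8–H bond is flanked by the aryl ketone and the ester and carries the aryloxy oxygen, so it enolises in neutral buffer, whereas the product has lost the ketone and is configurationally stable. Chemoselectivity comes from the cofactor, which reduces only the ketone and leaves the propenyl and allyl alkenes and the ester alone. The panel should include reductases evolved for bulky diaryl ketones and short-chain dehydrogenases that bind 1-aryl-2-aryloxypropanone skeletons.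

Step 7
Reactants: 11 ethyl (2R,3R)-3-[4-(allyloxy)-3,5-dimethoxyphenyl]-2-[2,6-dimethoxy-4-((E)-prop-1-enyl)phenoxy]-3-hydroxypropanoate
Product: 12 (1R,2S)-1-[4-(allyloxy)-3,5-dimethoxyphenyl]-2-[2,6-dimethoxy-4-((E)-prop-1-enyl)phenoxy]propane-1,3-diol
Conditions: NaBH4, THF/H2O (3:1), 0 °C to rt
Reagents that add atoms: none
Why: Borohydride reduction of an ester activated by the α-aryloxy and β-hydroxy groups, the usual way to the 1,3-diols of arylglycerol β-aryl ethers. The protic medium destroys any borane, so neither alkene is hydroborated (a risk with LiBH4 in ether solvents), and C7 and C8 are not touched.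

Step 8
Reactants: 12 (1R,2S)-1-[4-(allyloxy)-3,5-dimethoxyphenyl]-2-[2,6-dimethoxy-4-((E)-prop-1-enyl)phenoxy]propane-1,3-diol
Product: 13 (2S,3R)-3-[4-(allyloxy)-3,5-dimethoxyphenyl]-2-[2,6-dimethoxy-4-((E)-prop-1-enyl)phenoxy]-3-hydroxypropyl 4-methylbenzenesulfonate
Conditions: TsCl (1.1 equiv), Et3N, DMAP (cat.), CH2Cl2, 0 °C
Reagents that add atoms: 4-methylbenzenesulfonyl chloride, Cc1ccc(cc1)S(=O)(=O)Cl
Why: Selective sulfonylation of the primary hydroxyl; the secondary benzylic hydroxyl is shielded by ring A and the neighbouring aryloxy group and reacts much more slowly at 0 °C with a slight excess of reagent.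

Step 9
Reactants: 13 (2S,3R)-3-[4-(allyloxy)-3,5-dimethoxyphenyl]-2-[2,6-dimethoxy-4-((E)-prop-1-enyl)phenoxy]-3-hydroxypropyl 4-methylbenzenesulfonate
Product: 14 (1R,2S)-1-[4-(allyloxy)-3,5-dimethoxyphenyl]-2-[2,6-dimethoxy-4-((E)-prop-1-enyl)phenoxy]propan-1-ol
Conditions: LiEt3BH (3 equiv), THF, 0 °C to rt
Reagents that add atoms: none
Why: SN2 displacement of the primary tosylate by hydride; the first equivalent deprotonates the C7 hydroxyl to a lithium alkoxide tied up by BEt3, which is a poor nucleophile for oxetane closure, and neither stereocentre takes part.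

Step 10
Reactants: 14 (1R,2S)-1-[4-(allyloxy)-3,5-dimethoxyphenyl]-2-[2,6-dimethoxy-4-((E)-prop-1-enyl)phenoxy]propan-1-ol
Product: 15 (1R,2S)-1-(4-hydroxy-3,5-dimethoxyphenyl)-2-[2,6-dimethoxy-4-((E)-prop-1-enyl)phenoxy]propan-1-ol
Conditions: Pd(PPh3)4 (5 mol%), morpholine, THF, rt
Reagents that add atoms: none
Why: Tsuji–Trost deallylation: zerovalent palladium ionises the allyl aryl ether to a π-allyl complex and the phenoxide, and morpholine captures the allyl group; the neutral, room-temperature conditions leave the propenyl alkene, the benzylic carbinol and both stereocentres untouched.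

## Compound list

1 | 4-allyl-2,6-dimethoxyphenol | C=CCc1cc(OC)c(O)c(OC)c1 | starting material
2 | (E)-2,6-dimethoxy-4-(prop-1-enyl)phenol | C/C=C/c1cc(OC)c(O)c(OC)c1 | intermediate
3 | ethyl bromoacetate | CCOC(=O)CBr | starting material
4 | ethyl 2-[2,6-dimethoxy-4-((E)-prop-1-enyl)phenoxy]acetate | C/C=C/c1cc(OC)c(OCC(=O)OCC)c(OC)c1 | intermediate
5 | syringic acid (4-hydroxy-3,5-dimethoxybenzoic acid) | COc1cc(C(=O)O)cc(OC)c1O | starting material
6 | allyl 4-(allyloxy)-3,5-dimethoxybenzoate | C=CCOC(=O)c1cc(OC)c(OCC=C)c(OC)c1 | intermediate (not isolated)
7 | 4-(allyloxy)-3,5-dimethoxybenzoic acid | C=CCOc1c(OC)cc(C(=O)O)cc1OC | intermediate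
8 | 4-(allyloxy)-3,5-dimethoxybenzoyl chloride | C=CCOc1c(OC)cc(C(=O)Cl)cc1OC | intermediate
9 | lithium enolate of ethyl 2-[2,6-dimethoxy-4-((E)-prop-1-enyl)phenoxy]acetate | C/C=C/c1cc(OC)c(OC=C(O[Li])OCC)c(OC)c1 | intermediate (not isolated)
10 | racemic ethyl 3-[4-(allyloxy)-3,5-dimethoxyphenyl]-2-[2,6-dimethoxy-4-((E)-prop-1-enyl)phenoxy]-3-oxopropanoate | C/C=C/c1cc(OC)c(OC(C(=O)OCC)C(=O)c2cc(OC)c(OCC=C)c(OC)c2)c(OC)c1 | intermediate
11 | ethyl (2R,3R)-3-[4-(allyloxy)-3,5-dimethoxyphenyl]-2-[2,6-dimethoxy-4-((E)-prop-1-enyl)phenoxy]-3-hydroxypropanoate | C/C=C/c1cc(OC)c(O[C@@H](C(=O)OCC)[C@H](O)c2cc(OC)c(OCC=C)c(OC)c2)c(OC)c1 | intermediate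
12 | (1R,2S)-1-[4-(allyloxy)-3,5-dimethoxyphenyl]-2-[2,6-dimethoxy-4-((E)-prop-1-enyl)phenoxy]propane-1,3-diol | C/C=C/c1cc(OC)c(O[C@@H](CO)[C@H](O)c2cc(OC)c(OCC=C)c(OC)c2)c(OC)c1 | intermediate
13 | (2S,3R)-3-[4-(allyloxy)-3,5-dimethoxyphenyl]-2-[2,6-dimethoxy-4-((E)-prop-1-enyl)phenoxy]-3-hydroxypropyl 4-methylbenzenesulfonate | C/C=C/c1cc(OC)c(O[C@@H](COS(=O)(=O)c3ccc(C)cc3)[C@H](O)c2cc(OC)c(OCC=C)c(OC)c2)c(OC)c1 | intermediate
14 | (1R,2S)-1-[4-(allyloxy)-3,5-dimethoxyphenyl]-2-[2,6-dimethoxy-4-((E)-prop-1-enyl)phenoxy]propan-1-ol | C/C=C/c1cc(OC)c(O[C@@H](C)[C@H](O)c2cc(OC)c(OCC=C)c(OC)c2)c(OC)c1 | intermediate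
15 | (1R,2S)-1-(4-hydroxy-3,5-dimethoxyphenyl)-2-[2,6-dimethoxy-4-((E)-prop-1-enyl)phenoxy]propan-1-ol | C/C=C/c1cc(OC)c(O[C@@H](C)[C@H](O)c2cc(OC)c(O)c(OC)c2)c(OC)c1 | target

## Step count and risks

Total: 10 steps. Longest linear sequence: 8 steps (steps 1, 2, 5–10, or equally steps 3, 4, 5–10).

Step 6 (key step). The ketone, flanked by two bulky aryl-bearing groups, may not be accepted by any panel member. The accepted face or epimer may lead to a syn isomer or to the enantiomer. Reduction of the unwanted C8 epimer may outrun enolisation, which would lower the diastereomer purity. Slow hydrolysis and decarboxylation of the β-keto ester in buffer may drain the substrate. The fallback is a chemical reduction followed by inversion; it sets out from 10 and returns at 11. Transfer hydrogenation of 10 with RuCl[(R,R)-TsDPEN](p-cymene) in HCO2H/Et3N works under the same dynamic conditions. This catalyst class is syn-selective for α-alkoxy β-keto esters, so it is aimed not at 11 but at its C7 epimer, ethyl (2R,3S)-3-[4-(allyloxy)-3,5-dimethoxyphenyl]-2-[2,6-dimethoxy-4-((E)-prop-1-enyl)phenoxy]-3-hydroxypropanoate F1, in which C8 is already correct. The ligand enantiomer is chosen on the usual model in which the aryl group of the ketone is recognised by the arene ligand. Mitsunobu inversion at C7 (4-nitrobenzoic acid, PPh3, diisopropyl azodicarboxylate) should give ethyl (2R,3R)-3-[4-(allyloxy)-3,5-dimethoxyphenyl]-2-[2,6-dimethoxy-4-((E)-prop-1-enyl)phenoxy]-3-(4-nitrobenzoyloxy)propanoate F2. K2CO3 in ethanol at 0 °C then removes the activated benzoate and returns 11. The inversion itself carries a risk of partial ionisation at the electron-rich benzylic carbon.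

Step 5. The acid chloride may be consumed by O-acylation of the enolate or of the product enolate, by double acylation, or by the amide base. The fallback replaces acylation by aldol addition and oxidation; it sets out from 4 and returns at 10. Commercial syringaldehyde F3 is allylated (allyl bromide, K2CO3, DMF) to 4-(allyloxy)-3,5-dimethoxybenzaldehyde F4. Enolate 9, generated from 4 with LiN(i-Pr)2 at −78 °C, adds to F4 to give ethyl 3-[4-(allyloxy)-3,5-dimethoxyphenyl]-2-[2,6-dimethoxy-4-((E)-prop-1-enyl)phenoxy]-3-hydroxypropanoate F5 as a mixture of racemic diastereomers. Dess–Martin periodinane in CH2Cl2 oxidises the benzylic alcohol of F5 to 10; the diastereomer mixture is of no consequence because both centres are erased or labile in 10.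

Step 9. The C7 alkoxide may displace the tosylate internally (oxetane closure), or base-induced elimination with loss of the aryloxide may compete with hydride delivery. The fallback masks the hydroxyl; it sets out from 13 and returns at 14. Silylation with Et3SiCl and imidazole in DMF gives (2S,3R)-3-[4-(allyloxy)-3,5-dimethoxyphenyl]-2-[2,6-dimethoxy-4-((E)-prop-1-enyl)phenoxy]-3-(triethylsilyloxy)propyl 4-methylbenzenesulfonate F6. LiEt3BH then reduces the tosylate, with no alkoxide present, to triethyl{(1R,2S)-1-[4-(allyloxy)-3,5-dimethoxyphenyl]-2-[2,6-dimethoxy-4-((E)-prop-1-enyl)phenoxy]propoxy}silane F7. Bu4NF in THF removes the silyl group to give 14.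

Step 1. The double-bond migration may stop short of completion or leave some Z isomer that cannot be separated from the E compound. The fallback builds the propenyl group by cross-coupling; it sets out from 3 and returns at 4, bypassing 1 and 2. Commercial 4-bromo-2,6-dimethoxyphenol F8 is alkylated with 3 (K2CO3, acetone) to ethyl 2-(4-bromo-2,6-dimethoxyphenoxy)acetate F9. Suzuki–Miyaura coupling of F9 with geometrically pure (E)-prop-1-enylboronic acid pinacol ester (Pd(dppf)Cl2, K3PO4, dioxane/H2O, 80 °C) gives 4 with the alkene geometry fixed by the reagent.

## Further compounds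

F1 | step 6 | ethyl (2R,3S)-3-[4-(allyloxy)-3,5-dimethoxyphenyl]-2-[2,6-dimethoxy-4-((E)-prop-1-enyl)phenoxy]-3-hydroxypropanoate | C/C=C/c1cc(OC)c(O[C@@H](C(=O)OCC)[C@@H](O)c2cc(OC)c(OCC=C)c(OC)c2)c(OC)c1
F2 | step 6 | ethyl (2R,3R)-3-[4-(allyloxy)-3,5-dimethoxyphenyl]-2-[2,6-dimethoxy-4-((E)-prop-1-enyl)phenoxy]-3-(4-nitrobenzoyloxy)propanoate | C/C=C/c1cc(OC)c(O[C@@H](C(=O)OCC)[C@H](OC(=O)c3ccc(cc3)[N+](=O)[O-])c2cc(OC)c(OCC=C)c(OC)c2)c(OC)c1
F3 | step 5 | syringaldehyde (4-hydroxy-3,5-dimethoxybenzaldehyde, purchased) | COc1cc(C=O)cc(OC)c1O
F4 | step 5 | 4-(allyloxy)-3,5-dimethoxybenzaldehyde | C=CCOc1c(OC)cc(C=O)cc1OC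
F5 | step 5 | ethyl 3-[4-(allyloxy)-3,5-dimethoxyphenyl]-2-[2,6-dimethoxy-4-((E)-prop-1-enyl)phenoxy]-3-hydroxypropanoate (racemic diastereomer mixture) | C/C=C/c1cc(OC)c(OC(C(=O)OCC)C(O)c2cc(OC)c(OCC=C)c(OC)c2)c(OC)c1
F6 | step 9 | (2S,3R)-3-[4-(allyloxy)-3,5-dimethoxyphenyl]-2-[2,6-dimethoxy-4-((E)-prop-1-enyl)phenoxy]-3-(triethylsilyloxy)propyl 4-methylbenzenesulfonate | C/C=C/c1cc(OC)c(O[C@@H](COS(=O)(=O)c3ccc(C)cc3)[C@H](O[Si](CC)(CC)CC)c2cc(OC)c(OCC=C)c(OC)c2)c(OC)c1
F7 | step 9 | triethyl{(1R,2S)-1-[4-(allyloxy)-3,5-dimethoxyphenyl]-2-[2,6-dimethoxy-4-((E)-prop-1-enyl)phenoxy]propoxy}silane | C/C=C/c1cc(OC)c(O[C@@H](C)[C@H](O[Si](CC)(CC)CC)c2cc(OC)c(OCC=C)c(OC)c2)c(OC)c1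
F8 | step 1 | 4-bromo-2,6-dimethoxyphenol (purchased) | COc1cc(Br)cc(OC)c1O
F9 | step 1 | ethyl 2-(4-bromo-2,6-dimethoxyphenoxy)acetate | CCOC(=O)COc1c(OC)cc(Br)cc1OC
A1 | alternative 1 | (1R,2S)-2-(4-bromo-2,6-dimethoxyphenoxy)-1-(3,5-dimethoxy-4-{[2-(trimethylsilyl)ethoxy]methoxy}phenyl)propan-1-ol | COc1cc(Br)cc(OC)c1O[C@@H](C)[C@H](O)c1cc(OC)c(OCOCC[Si](C)(C)C)c(OC)c1
A2 | alternative 1 | (Z)-5-bromo-2-{[1-(3,5-dimethoxy-4-{[2-(trimethylsilyl)ethoxy]methoxy}phenyl)prop-1-en-2-yl]oxy}-1,3-dimethoxybenzene | COc1cc(Br)cc(OC)c1O/C(C)=C\c1cc(OC)c(OCOCC[Si](C)(C)C)c(OC)c1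
A3 | alternative 2 | (1R,2S)-1-[3,5-dimethoxy-4-(triisopropylsilyloxy)phenyl]-2-[2,6-dimethoxy-4-((E)-prop-1-enyl)phenoxy]propan-1-ol | C/C=C/c1cc(OC)c(O[C@@H](C)[C@H](O)c2cc(OC)c(O[Si](C(C)C)(C(C)C)C(C)C)c(OC)c2)c(OC)c1
A4 | alternative 2 | (S)-2-[2,6-dimethoxy-4-((E)-prop-1-enyl)phenoxy]propanal | C/C=C/c1cc(OC)c(O[C@@H](C)C=O)c(OC)c1
A5 | alternative 2 | (4-bromo-2,6-dimethoxyphenoxy)triisopropylsilane | COc1cc(Br)cc(OC)c1O[Si](C(C)C)(C(C)C)C(C)C
A6 | alternative 2 | ethyl (R)-lactate | C[C@@H](O)C(=O)OCC
A7 | alternative 3 | (S)-4-benzyl-3-{(2R,3R)-3-[3,5-dimethoxy-4-(triisopropylsilyloxy)phenyl]-2-[2,6-dimethoxy-4-((E)-prop-1-enyl)phenoxy]-3-hydroxypropanoyl}-1,3-oxazolidine-2-thione | C/C=C/c1cc(OC)c(O[C@@H](C(=O)N2[C@@H](Cc3ccccc3)COC2=S)[C@H](O)c2cc(OC)c(O[Si](C(C)C)(C(C)C)C(C)C)c(OC)c2)c(OC)c1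
A8 | alternative 3 | (S)-4-benzyl-3-{2-[2,6-dimethoxy-4-((E)-prop-1-enyl)phenoxy]acetyl}-1,3-oxazolidine-2-thione | C/C=C/c1cc(OC)c(OCC(=O)N2[C@@H](Cc3ccccc3)COC2=S)c(OC)c1
A9 | alternative 3 | 3,5-dimethoxy-4-(triisopropylsilyloxy)benzaldehyde | COc1cc(C=O)cc(OC)c1O[Si](C(C)C)(C(C)C)C(C)C
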